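**Retrosynthetic overview**
- Target ⇒ its tris(isopropyl ether) (BCl3 deprotection) ⇒ C3–aryl bond by Suzuki coupling of a benzofuran-3-yl triflate with a (3,5-dialkoxy-2,4-dimethylphenyl)boronate.
- Triflate ⇒ 2-(2-methoxycarbonylethyl)benzofuran-3(2H)-one ⇒ (decarboxylation) quaternary β-keto ester ⇒ key C–C bond: intermolecular Michael addition of a tert-butyl 3-hydroxybenzofuran-2-carboxylate to methyl acrylate.
- β-Keto ester ⇒ (Dieckmann) aryloxyacetate ⇒ methyl orsellinate + tert-butyl bromoacetate; the orsellinate fixes the 4-methyl/6-oxygen pattern without regiochemical ambiguity.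
- Arylboronate ⇒ aryl bromide ⇒ (formylation/deoxygenation for the second methyl) meta-bromide ⇒ (sterically controlled C–H borylation/bromination) 2-methylresorcinol.
- Ring order: benzene ring A is bought (orsellinate); furanone ring B is closed by the Dieckmann step and aromatised at the triflation; the pre-built aryl ring C is attached last.

Assumption: the SMILES has no stereocentre and no axial descriptor, so no stereocontrol is needed; the hindered aryl–benzofuran axis is left unspecified.

**Route**

Step 1
Reactants: 1 methyl 2,4-dihydroxy-6-methylbenzoate (methyl orsellinate)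
Product: 2 methyl 2-hydroxy-4-isopropoxy-6-methylbenzoate
Conditions: 2-bromopropane (1.3 equiv), K2CO3 (1.5 equiv), DMF, 55 °C
Reagents that add atoms: 2-bromopropane, CC(C)Br
Why: Williamson etherification is selective for the 4-OH because the 2-OH is hydrogen-bonded to the ester carbonyl and much less nucleophilic.

Step 2
Reactants: 2 methyl 2-hydroxy-4-isopropoxy-6-methylbenzoate; 3 tert-butyl bromoacetate
Product: 4 methyl 2-(2-tert-butoxy-2-oxoethoxy)-4-isopropoxy-6-methylbenzoate
Conditions: K2CO3 (2 equiv), DMF, 60 °C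
Reagents that add atoms: none
Why: Williamson O-alkylation of the remaining phenol with a highly reactive α-bromo ester proceeds cleanly in a dipolar aprotic solvent.

Step 3
Reactants: 4 methyl 2-(2-tert-butoxy-2-oxoethoxy)-4-isopropoxy-6-methylbenzoate
Product: 5 tert-butyl 3-hydroxy-6-isopropoxy-4-methylbenzofuran-2-carboxylate
Conditions: KOt-Bu (2.2 equiv), THF, 0 °C → rt; then 1 M HCl
Reagents that add atoms: none
Why: Dieckmann (intramolecular Claisen) condensation, in which the aryloxyacetate enolate closes the five-membered ring onto the neighbouring benzoate and the equilibrium is pulled through by deprotonation of the acidic 3-hydroxybenzofuran-2-carboxylate.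

Step 4 (key step)
Reactants: 5 tert-butyl 3-hydroxy-6-isopropoxy-4-methylbenzofuran-2-carboxylate; 6 methyl acrylate
Product: 7 tert-butyl 6-isopropoxy-2-(3-methoxy-3-oxopropyl)-4-methyl-3-oxo-2,3-dihydrobenzofuran-2-carboxylate (racemic)
Conditions: methyl acrylate (3 equiv), DBU (0.2 equiv), MeCN, rt → 40 °C
Reagents that add atoms: none
Why: Intermolecular Michael addition of the β-keto ester enolate through C-2 under reversible, thermodynamic conditions; only one addition is possible because no α-hydrogen remains, and the quaternary centre forms as a racemate that is erased in steps 5 and 6.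

Step 5
Reactants: 7 tert-butyl 6-isopropoxy-2-(3-methoxy-3-oxopropyl)-4-methyl-3-oxo-2,3-dihydrobenzofuran-2-carboxylate
Product: 9 methyl 3-(6-isopropoxy-4-methyl-3-oxo-2,3-dihydrobenzofuran-2-yl)propanoate (racemic), via β-keto acid 8 (not isolated)
Conditions: TFA/CH2Cl2 (1:3), rt; evaporate; toluene, 80 °C (argon)
Reagents that add atoms: none
Why: Acidolysis of the tert-butyl ester (loss of isobutene) leaves the methyl ester and aryl isopropyl ether untouched, and the β-keto acid decarboxylates through the usual cyclic transition state on warming.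

Step 6
Reactants: 9 methyl 3-(6-isopropoxy-4-methyl-3-oxo-2,3-dihydrobenzofuran-2-yl)propanoate
Product: 10 methyl 3-[6-isopropoxy-4-methyl-3-(trifluoromethylsulfonyloxy)benzofuran-2-yl]propanoate
Conditions: Tf2O (1.2 equiv), i-Pr2NEt (1.5 equiv), CH2Cl2, −78 → 0 °C (argon)
Reagents that add atoms: trifluoromethanesulfonic anhydride, O=S(=O)(OS(=O)(=O)C(F)(F)F)C(F)(F)F
Why: The ketone enolises towards the aromatic 3-hydroxybenzofuran and the enolate is O-sulfonylated, giving the enol triflate and removing the C-2 stereocentre; the far less acidic ester is not touched.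

Step 7
Reactants: 11 2-methylbenzene-1,3-diol (2-methylresorcinol)
Product: 12 1,3-diisopropoxy-2-methylbenzene
Conditions: 2-bromopropane (4 equiv), K2CO3 (4 equiv), DMF, 70 °C
Reagents that add atoms: 2-bromopropane, CC(C)Br
Why: Double Williamson etherification of a simple resorcinol is routine and gives the protecting group that is later removed in the presence of the methyl ester.

Step 8
Reactants: 12 1,3-diisopropoxy-2-methylbenzene
Product: 14 5-bromo-1,3-diisopropoxy-2-methylbenzene, via arylboronate 13 (not isolated)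
Conditions: [Ir(OMe)(cod)]2 (1.5 mol%), 4,4'-di-tert-butyl-2,2'-bipyridine (3 mol%), B2pin2 (1.0 equiv), THF, 80 °C; evaporate; CuBr2 (3 equiv), MeOH/H2O 1:1, 80 °C
Reagents that add atoms: bis(pinacolato)diboron, CC1(C)OB(OC1(C)C)B1OC(C)(C)C(C)(C)O1 (boron of intermediate 13); CuBr2, [Cu+2].[Br-].[Br-] (bromine of 14)
Why: Iridium-catalysed C–H borylation is sterically controlled and takes the only ring hydrogen without an ortho substituent (meta to both ethers), and CuBr2 bromodeboronation in the same flask gives the meta-bromide that electrophilic bromination cannot give.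

Step 9
Reactants: 14 5-bromo-1,3-diisopropoxy-2-methylbenzene
Product: 15 6-bromo-2,4-diisopropoxy-3-methylbenzaldehyde
Conditions: POCl3 (3 equiv), DMF, 0 → 90 °C; then H2O, 50 °C
Reagents that add atoms: N,N-dimethylformamide, CN(C)C=O (formyl carbon); water, O (formyl oxygen on hydrolysis)
Why: Vilsmeier–Haack formylation, where the two equivalent free positions are each ortho to one isopropoxy group and para to the other, so only this aldehyde can form.

Step 10
Reactants: 15 6-bromo-2,4-diisopropoxy-3-methylbenzaldehyde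
Product: 16 1-bromo-3,5-diisopropoxy-2,4-dimethylbenzene
Conditions: Et3SiH (3 equiv), TFA/CH2Cl2 (1:1), 0 °C → rt
Reagents that add atoms: none
Why: Ionic hydrogenation, in which the ortho,para-dialkoxy-stabilised benzylic cation is reduced twice by the silane down to the methyl group while the aryl bromide and ethers are inert.

Step 11
Reactants: 16 1-bromo-3,5-diisopropoxy-2,4-dimethylbenzene
Product: 18 2-(3,5-diisopropoxy-2,4-dimethylphenyl)-4,4,5,5-tetramethyl-1,3,2-dioxaborolane, via aryllithium 17 (not isolated)
Conditions: n-BuLi (1.1 equiv), THF, −78 °C; then 2-isopropoxy-4,4,5,5-tetramethyl-1,3,2-dioxaborolane (1.5 equiv), −78 °C → rt; H2O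
Reagents that add atoms: n-butyllithium, [Li]CCCC (lithium of intermediate 17); 2-isopropoxy-4,4,5,5-tetramethyl-1,3,2-dioxaborolane, CC(C)OB1OC(C)(C)C(C)(C)O1
Why: Bromine–lithium exchange is fast at −78 °C and the aryllithium is trapped by the borate ester to give a bench-stable pinacol boronate.

Step 12
Reactants: 10 methyl 3-[6-isopropoxy-4-methyl-3-(trifluoromethylsulfonyloxy)benzofuran-2-yl]propanoate; 18 2-(3,5-diisopropoxy-2,4-dimethylphenyl)-4,4,5,5-tetramethyl-1,3,2-dioxaborolane
Product: 19 methyl 3-[3-(3,5-diisopropoxy-2,4-dimethylphenyl)-6-isopropoxy-4-methylbenzofuran-2-yl]propanoate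
Conditions: Pd(OAc)2 (5 mol%), 2-dicyclohexylphosphino-2',6'-dimethoxybiphenyl (SPhos, 10 mol%), K3PO4 (3 equiv), toluene/H2O 10:1, 90 °C (degassed)
Reagents that add atoms: none
Why: Suzuki–Miyaura coupling, where the bulky electron-rich biarylphosphine allows oxidative addition of the enol triflate and formation of the tri-ortho-substituted aryl–heteroaryl bond, and K3PO4 spares the methyl ester.

Step 13
Reactants: 19 methyl 3-[3-(3,5-diisopropoxy-2,4-dimethylphenyl)-6-isopropoxy-4-methylbenzofuran-2-yl]propanoate
Product: 20 Talarominine A, methyl 3-[3-(3,5-dihydroxy-2,4-dimethylphenyl)-6-hydroxy-4-methylbenzofuran-2-yl]propanoate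
Conditions: BCl3 (1 M in CH2Cl2, 9 equiv), CH2Cl2, −78 → 0 °C; then H2O
Reagents that add atoms: none
Why: Lewis-acid dealkylation, where BCl3 cleaves secondary-alkyl aryl ethers at or below 0 °C by chloride attack on the coordinated isopropyl group, conditions under which the methyl ester and the benzofuran survive.

**Compound list**
1 | methyl 2,4-dihydroxy-6-methylbenzoate (methyl orsellinate) | COC(=O)c1c(C)cc(O)cc1O | starting material
2 | methyl 2-hydroxy-4-isopropoxy-6-methylbenzoate | COC(=O)c1c(C)cc(OC(C)C)cc1O | intermediate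
3 | tert-butyl bromoacetate | CC(C)(C)OC(=O)CBr | starting material
4 | methyl 2-(2-tert-butoxy-2-oxoethoxy)-4-isopropoxy-6-methylbenzoate | COC(=O)c1c(C)cc(OC(C)C)cc1OCC(=O)OC(C)(C)C | intermediate
5 | tert-butyl 3-hydroxy-6-isopropoxy-4-methylbenzofuran-2-carboxylate | CC(C)(C)OC(=O)c1oc2cc(OC(C)C)cc(C)c2c1O | intermediate
6 | methyl acrylate | C=CC(=O)OC | starting material
7 | tert-butyl 6-isopropoxy-2-(3-methoxy-3-oxopropyl)-4-methyl-3-oxo-2,3-dihydrobenzofuran-2-carboxylate (racemic) | COC(=O)CCC1(C(=O)OC(C)(C)C)Oc2cc(OC(C)C)cc(C)c2C1=O | intermediate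
8 | 6-isopropoxy-2-(3-methoxy-3-oxopropyl)-4-methyl-3-oxo-2,3-dihydrobenzofuran-2-carboxylic acid (racemic) | COC(=O)CCC1(C(=O)O)Oc2cc(OC(C)C)cc(C)c2C1=O | intermediate (not isolated)
9 | methyl 3-(6-isopropoxy-4-methyl-3-oxo-2,3-dihydrobenzofuran-2-yl)propanoate (racemic) | COC(=O)CCC1Oc2cc(OC(C)C)cc(C)c2C1=O | intermediate
10 | methyl 3-[6-isopropoxy-4-methyl-3-(trifluoromethylsulfonyloxy)benzofuran-2-yl]propanoate | COC(=O)CCc1oc2cc(OC(C)C)cc(C)c2c1OS(=O)(=O)C(F)(F)F | intermediate
11 | 2-methylbenzene-1,3-diol (2-methylresorcinol) | Cc1c(O)cccc1O | starting material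
12 | 1,3-diisopropoxy-2-methylbenzene | Cc1c(OC(C)C)cccc1OC(C)C | intermediate
13 | 2-(3,5-diisopropoxy-4-methylphenyl)-4,4,5,5-tetramethyl-1,3,2-dioxaborolane | Cc1c(OC(C)C)cc(B2OC(C)(C)C(C)(C)O2)cc1OC(C)C | intermediate (not isolated)
14 | 5-bromo-1,3-diisopropoxy-2-methylbenzene | Cc1c(OC(C)C)cc(Br)cc1OC(C)C | intermediate
15 | 6-bromo-2,4-diisopropoxy-3-methylbenzaldehyde | Cc1c(OC(C)C)cc(Br)c(C=O)c1OC(C)C | intermediate
16 | 1-bromo-3,5-diisopropoxy-2,4-dimethylbenzene | Cc1c(OC(C)C)cc(Br)c(C)c1OC(C)C | intermediate
17 | (3,5-diisopropoxy-2,4-dimethylphenyl)lithium | [Li]c1cc(OC(C)C)c(C)c(OC(C)C)c1C | intermediate (not isolated)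
18 | 2-(3,5-diisopropoxy-2,4-dimethylphenyl)-4,4,5,5-tetramethyl-1,3,2-dioxaborolane | Cc1c(OC(C)C)cc(B2OC(C)(C)C(C)(C)O2)c(C)c1OC(C)C | intermediate
19 | methyl 3-[3-(3,5-diisopropoxy-2,4-dimethylphenyl)-6-isopropoxy-4-methylbenzofuran-2-yl]propanoate | COC(=O)CCc1oc2cc(OC(C)C)cc(C)c2c1-c1cc(OC(C)C)c(C)c(OC(C)C)c1C | intermediate
20 | Talarominine A, methyl 3-[3-(3,5-dihydroxy-2,4-dimethylphenyl)-6-hydroxy-4-methylbenzofuran-2-yl]propanoate | COC(=O)CCc1oc2cc(O)cc(C)c2c1-c1cc(O)c(C)c(O)c1C | target

**Summary**
Total step count: 13 (steps 5, 8 and 11 each run in one flask through a non-isolated intermediate).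
Longest linear sequence: 8 steps (1 → 2 → 4 → 5 → 7 → 9 → 10 → 19 → 20). The aryl branch from 11 is 5 steps to boronate 18.

**Three steps most likely to fail, each with a fallback**

Step 12 (Suzuki coupling). The new bond has three flanking groups (the C-2 chain, the peri C-4 methyl and the aryl ortho-methyl). The electron-rich, ortho-substituted boronate can protodeboronate, and the triflate can hydrolyse back to ketone 9. Fallback: a base-free Negishi coupling. Set out from bromide 16 and generate aryllithium 17 as in step 11 (n-BuLi, THF, −78 °C). Transmetalate with ZnCl2 to (3,5-diisopropoxy-2,4-dimethylphenyl)zinc chloride F1. Couple F1 with triflate 10 (Pd2(dba)3, 2-dicyclohexylphosphino-2',4',6'-triisopropylbiphenyl, THF, 60 °C) to come back to the route at 19.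

Step 6 (enol triflation). The 2-alkylbenzofuran-3(2H)-one 9 is prone to autoxidation, and the C-3 oxygen sits next to the peri methyl. Fallback: reach the coupling through a 3-bromobenzofuran instead of an enol sulfonate. Set out from ketone 9 and reduce with NaBH4 (MeOH, 0 °C) to methyl 3-(3-hydroxy-6-isopropoxy-4-methyl-2,3-dihydrobenzofuran-2-yl)propanoate F2 (diastereomer mixture). Dehydrate with p-TsOH in refluxing MeOH (MeOH keeps the methyl ester) to methyl 3-(6-isopropoxy-4-methylbenzofuran-2-yl)propanoate F3. Brominate the free C-3 position with NBS (MeCN, 0 °C) to methyl 3-(3-bromo-6-isopropoxy-4-methylbenzofuran-2-yl)propanoate F4; competing bromination of the alkoxy-activated benzo ring is the point to watch. Suzuki coupling of F4 with boronate 18 under the step 12 conditions comes back to the route at 19.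

Step 9 (Vilsmeier formylation). The position attacked is squeezed between bromine and an isopropoxy group, and hot POCl3/DMF could slowly dealkylate. Fallback: install the methyl directly by directed ortho-lithiation instead of electrophilic substitution. Set out from bromide 14 and treat with lithium 2,2,6,6-tetramethylpiperidide (THF, −78 °C). This deprotonates the only kind of ring C–H, which is acidified by both Br and the ether, to give (6-bromo-2,4-diisopropoxy-3-methylphenyl)lithium F5. Keep it at −78 °C to avoid aryne formation and quench with MeI to come back to the route at 16, skipping 15.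

**Further compounds**
F1 | step 12 | (3,5-diisopropoxy-2,4-dimethylphenyl)zinc chloride | Cl[Zn]c1cc(OC(C)C)c(C)c(OC(C)C)c1C
F2 | step 6 | methyl 3-(3-hydroxy-6-isopropoxy-4-methyl-2,3-dihydrobenzofuran-2-yl)propanoate (racemic diastereomer mixture) | COC(=O)CCC1Oc2cc(OC(C)C)cc(C)c2C1O
F3 | step 6 | methyl 3-(6-isopropoxy-4-methylbenzofuran-2-yl)propanoate | COC(=O)CCc1cc2c(C)cc(OC(C)C)cc2o1
F4 | step 6 | methyl 3-(3-bromo-6-isopropoxy-4-methylbenzofuran-2-yl)propanoate | COC(=O)CCc1oc2cc(OC(C)C)cc(C)c2c1Br
F5 | step 9 | (6-bromo-2,4-diisopropoxy-3-methylphenyl)lithium | [Li]c1c(Br)cc(OC(C)C)c(C)c1OC(C)C
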